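## Retrosynthetic overview

1. Target ⇐ phenol desilylation ⇐ silyl-protected vanillate; the C8–O acyl bond and the C6 carbinol are installed together on the ring diol by a samarium-catalysed Oppenauer/Evans–Tishchenko redox relay with O-silyl vanillin (new step).
2. Ten-membered carbocycle (the only ring formed, closed after all stereocentres are in place) ⇐ ring-closing metathesis at C1=C10 of an acyclic triene diol.
3. (Z)-C4=C5 olefin ⇐ hydroxyl-directed syn methylmagnesiation of the C4≡C5 propargylic alcohol.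
4. C8 carbinol ⇐ phosphoric-acid-catalysed methallylboration; C6–C7 bond and the first stereocentres ⇐ amine-catalysed anti cross-aldol of 3-methylbutanal with hept-6-en-2-ynal (from hex-1-en-5-yne).
5. Order: aldol (C6, C7) → allylation (C8) → Z-olefin → ring closure → acyl/redox relay → deprotection.

Locants used below (ring atoms of the target): C8 = ester carbinol, C9 = CH2, C10 = C(Me), C1 = CH=, C2, C3 = CH2, C4 = C(Me), C5 = CH=, C6 = free carbinol, C7 = CH(iPr).

Assumption: the structure is taken exactly as drawn (both ring olefins Z; 6R,7R,8R in these locants), and the two organocatalysts are taken to show the facial senses known for simple aldehydes (D-proline-like anti aldol for the (R)-diarylprolinol; Re-face allyl transfer for (R)-TRIP).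

## Route

Step 1
Reactants: 1 hex-1-en-5-yne
Product: 2 hept-6-en-2-ynal
Conditions: n-BuLi, THF, −78 °C; DMF, −78 → 0 °C; poured into 10% aq KH2PO4/MTBE, 0 °C
Reagents that add atoms: N,N-dimethylformamide (DMF), CN(C)C=O
Why: Deprotonation of the terminal alkyne and formylation with DMF is the standard synthesis of 2-ynals; no stereocentre is formed.

Step 2
Reactants: 2 hept-6-en-2-ynal; 3 3-methylbutanal; 4 4,4,5,5-tetramethyl-2-(2-methylprop-2-en-1-yl)-1,3,2-dioxaborolane
Product: 6 (4R,5S,6S)-2-methyl-5-(propan-2-yl)dodeca-1,11-dien-7-yne-4,6-diol, via aldol aldehyde 5 (not isolated)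
Conditions: (R)-α,α-bis[3,5-bis(trifluoromethyl)phenyl]-2-pyrrolidinemethanol (10 mol%), H2O (3 equiv), 1,4-dioxane, rt; aq citric acid work-up, excess 3 evaporated; then 4, (R)-TRIP [(R)-3,3′-bis(2,4,6-triisopropylphenyl)-1,1′-binaphthyl-2,2′-diyl hydrogen phosphate] (5 mol%), 4 Å MS, toluene, −30 °C
Reagents that add atoms: none
Why: Enamine-catalysed anti-selective cross-aldol reaction (the catalyst hydroxyl hydrogen-bonds the non-enolisable ynal) sets C6 and C7 from achiral partners, and the chiral-phosphoric-acid-catalysed methallylboration then adds to the Re face of the aldehyde through a closed chair transition state under catalyst control to set C8 (7,8-syn, 6,8-anti).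

Step 3
Reactants: 6 (4R,5S,6S)-2-methyl-5-(propan-2-yl)dodeca-1,11-dien-7-yne-4,6-diol
Product: 7 (4R,5S,6R,7Z)-2,8-dimethyl-5-(propan-2-yl)dodeca-1,7,11-triene-4,6-diol
Conditions: MeMgBr (6 equiv), Fe(acac)3 (20 mol%), THF, −20 → 0 °C; aq NH4Cl
Reagents that add atoms: methylmagnesium bromide, C[Mg]Br
Why: Iron-catalysed, alkoxide-directed carbomagnesiation of a propargylic alcohol delivers methyl to the distal alkyne carbon (C4) and magnesium to the proximal one (C5) in a syn addition, so protonolysis leaves C3 cis to C6 (Z); no stereocentre is touched.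

Step 4
Reactants: 7 (4R,5S,6R,7Z)-2,8-dimethyl-5-(propan-2-yl)dodeca-1,7,11-triene-4,6-diol
Product: 8 (1R,2S,3R,4Z,8Z)-5,9-dimethyl-2-(propan-2-yl)cyclodeca-4,8-diene-1,3-diol
Conditions: second-generation Hoveyda–Grubbs catalyst (10 mol%), 1,4-benzoquinone (20 mol%), toluene (1 mM), 80 °C
Reagents that add atoms: none
Why: Ring-closing metathesis starts at the monosubstituted olefin and closes onto the 1,1-disubstituted olefin with loss of ethene, and in a ten-membered 1,5-diene ring that already holds one Z olefin the new trisubstituted C1=C10 olefin closes as the less strained Z isomer.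

Step 5
Reactants: 9 4-hydroxy-3-methoxybenzaldehyde (vanillin)
Product: 10 4-[(tert-butyldimethylsilyl)oxy]-3-methoxybenzaldehyde
Conditions: TBSCl, imidazole, CH2Cl2, rt
Reagents that add atoms: tert-butyldimethylsilyl chloride, CC(C)(C)[Si](C)(C)Cl
Why: Standard silylation of a phenol, which keeps the acidic phenol from quenching the samarium alkoxide catalyst of the next step.

Step 6
Reactants: 8 (1R,2S,3R,4Z,8Z)-5,9-dimethyl-2-(propan-2-yl)cyclodeca-4,8-diene-1,3-diol; 10 4-[(tert-butyldimethylsilyl)oxy]-3-methoxybenzaldehyde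
Product: 12 (1R,3Z,7Z,9R,10R)-9-hydroxy-3,7-dimethyl-10-(propan-2-yl)cyclodeca-3,7-dien-1-yl 4-[(tert-butyldimethylsilyl)oxy]-3-methoxybenzoate, via hydroxy enone 11 (not isolated)
Conditions: SmI2(OtBu) (20 mol%, from SmI2 and tBuOOtBu), 10 (4 equiv), THF, −10 °C → rt
Reagents that add atoms: none
Why: Proposed new method: a samarium-catalysed Oppenauer/Evans–Tishchenko redox relay, in which the trivalent samarium alkoxide of the allylic C6 carbinol first passes its hydride to one molecule of 10 through the usual six-membered Meerwein–Ponndorf–Verley/Oppenauer transition state (the conjugated Z-enone 11 is the thermodynamically favoured carbonyl, so C6 and not C8 is oxidised), after which the C8 hydroxyl adds to a second molecule of 10 and the samarium-bound hemiacetal returns a hydride intramolecularly to the C6 ketone from the face of the C8 oxygen, so that the acyl group ends on O8 and C6 is re-formed 1,3-anti (trans across the ring) to C8 whatever its configuration in 8; the closest known reactions are the SmI2-catalysed Evans–Tishchenko reduction of β-hydroxy ketones and the SmI2(OtBu)-catalysed Oppenauer oxidation of allylic alcohols, which have not been coupled in one flask to mono-acylate an allylic 1,3-diol.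

Step 7
Reactants: 12 (1R,3Z,7Z,9R,10R)-9-hydroxy-3,7-dimethyl-10-(propan-2-yl)cyclodeca-3,7-dien-1-yl 4-[(tert-butyldimethylsilyl)oxy]-3-methoxybenzoate
Product: 13 (1R,3Z,7Z,9R,10R)-9-hydroxy-3,7-dimethyl-10-(propan-2-yl)cyclodeca-3,7-dien-1-yl 4-hydroxy-3-methoxybenzoate
Conditions: KHF2, MeOH, rt
Reagents that add atoms: none
Why: Bifluoride-mediated desilylation cleaves only the aryl silyl ether (phenoxide is the good leaving group) and leaves the ester, the allylic alcohol, both olefins and all stereocentres untouched.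

## Compound list

1 | hex-1-en-5-yne | C=CCCC#C | starting material
2 | hept-6-en-2-ynal | C=CCCC#CC=O | intermediate
3 | 3-methylbutanal (isovaleraldehyde) | CC(C)CC=O | starting material
4 | 4,4,5,5-tetramethyl-2-(2-methylprop-2-en-1-yl)-1,3,2-dioxaborolane (methallylboronic acid pinacol ester) | CC(=C)CB1OC(C)(C)C(C)(C)O1 | starting material
5 | (2R,3S)-3-hydroxy-2-(propan-2-yl)non-8-en-4-ynal (aldol aldehyde; CHO = C8) | O=C[C@H](C(C)C)[C@H](O)C#CCCC=C | intermediate
6 | (4R,5S,6S)-2-methyl-5-(propan-2-yl)dodeca-1,11-dien-7-yne-4,6-diol | O[C@H](CC(C)=C)[C@H](C(C)C)[C@H](O)C#CCCC=C | intermediate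
7 | (4R,5S,6R,7Z)-2,8-dimethyl-5-(propan-2-yl)dodeca-1,7,11-triene-4,6-diol | O[C@H](CC(C)=C)[C@H](C(C)C)[C@H](O)/C=C(C)\CCC=C | intermediate
8 | (1R,2S,3R,4Z,8Z)-5,9-dimethyl-2-(propan-2-yl)cyclodeca-4,8-diene-1,3-diol (ring diol; C8-OH and C6-OH trans, C6-OH and iPr cis) | O[C@@H]1C/C(C)=C\CC/C(C)=C\[C@@H](O)[C@H]1C(C)C | intermediate
9 | 4-hydroxy-3-methoxybenzaldehyde (vanillin) | COc1cc(C=O)ccc1O | starting material
10 | 4-[(tert-butyldimethylsilyl)oxy]-3-methoxybenzaldehyde | COc1cc(C=O)ccc1O[Si](C)(C)C(C)(C)C | intermediate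
11 | (2Z,6Z,9R,10S)-9-hydroxy-3,7-dimethyl-10-(propan-2-yl)cyclodeca-2,6-dien-1-one (C6 ketone, C8 hydroxyl) | O[C@@H]1C/C(C)=C\CC/C(C)=C\C(=O)[C@H]1C(C)C | intermediate
12 | (1R,3Z,7Z,9R,10R)-9-hydroxy-3,7-dimethyl-10-(propan-2-yl)cyclodeca-3,7-dien-1-yl 4-[(tert-butyldimethylsilyl)oxy]-3-methoxybenzoate | COc1cc(C(=O)O[C@@H]2C/C(C)=C\CC/C(C)=C\[C@@H](O)[C@H]2C(C)C)ccc1O[Si](C)(C)C(C)(C)C | intermediate
13 | (1R,3Z,7Z,9R,10R)-9-hydroxy-3,7-dimethyl-10-(propan-2-yl)cyclodeca-3,7-dien-1-yl 4-hydroxy-3-methoxybenzoate | COc1cc(C(=O)O[C@@H]2C/C(C)=C\CC/C(C)=C\[C@@H](O)[C@H]2C(C)C)ccc1O | target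

## Step count and risks

Total steps: 7. Longest linear sequence: 6 (steps 1, 2, 3, 4, 6, 7; step 5 is a one-step side branch).

The three steps most likely to fail:

**Step 4 (ring-closing metathesis to a ten-membered ring with a trisubstituted olefin).** Oligomerisation or no closure is the main danger. The fallback closes the ring by an intramolecular B-alkyl Suzuki–Miyaura coupling at C3–C4 instead; it sets out from 3 and comes back at 8. Compound 3 is combined with commercial but-2-ynal under the aldol conditions of step 2 to give (2R,3S)-3-hydroxy-2-(propan-2-yl)hex-4-ynal F1, which is propargylated with allenylboronic acid pinacol ester and the TRIP enantiomer that delivers the group to the Re face, giving (4R,5S,6S)-5-(propan-2-yl)nona-1,7-diyne-4,6-diol F4. Zirconium-catalysed methylalumination of the terminal alkyne (Me3Al, Cp2ZrCl2 cat., ClCH2CH2Cl), chelation-controlled isomerisation on heating and iodinolysis (I2) give (1Z,4R,5S,6S)-1-iodo-2-methyl-5-(propan-2-yl)non-1-en-7-yne-4,6-diol F5, with iodine cis to C9. Coupling of F5 with potassium vinyltrifluoroborate (PdCl2(dppf), Cs2CO3, THF/H2O) gives (4S,5S,6R,8Z)-8-methyl-5-(propan-2-yl)undeca-8,10-dien-2-yne-4,6-diol F6. trans-Hydroalumination of the propargylic alcohol with NaAlH2(OCH2CH2OMe)2 followed by I2 at −78 °C gives (2Z,4S,5S,6R,8Z)-2-iodo-8-methyl-5-(propan-2-yl)undeca-2,8,10-triene-4,6-diol F7, with iodine cis to C6. Hydroboration of the terminal vinyl group with 9-BBN-H gives (2Z,4S,5S,6R,8Z)-11-(9-borabicyclo[3.3.1]nonan-9-yl)-2-iodo-8-methyl-5-(propan-2-yl)undeca-2,8-diene-4,6-diol F8, which is not isolated but cyclised under high dilution (PdCl2(dppf), AsPh3, Cs2CO3, DMF/THF/H2O) to 8; both olefin geometries are fixed before the ring closes.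

**Step 6 (the proposed redox relay).** Possible failures are direct crossed-Tishchenko acylation of either hydroxyl, oxidation at C8, retro-aldol opening or C7 epimerisation of 11, and over-oxidation of 12. The fallback uses known chemistry in two operations; it sets out from 8 and comes back at 12. Compound 8 is oxidised only at the allylic carbinol with activated MnO2 (CH2Cl2, rt) to the isolated hydroxy enone 11, and 11 is then submitted to the established Evans–Tishchenko reduction (SmI2 30 mol%, 10, THF, −10 °C) to give 12; no compound outside the list is made.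

**Step 3 (iron-catalysed methylmagnesiation of a free diol).** Regio- or stereochemical leakage would give the E olefin or the C5-methyl isomer. The fallback builds the Z olefin by hydroalumination/iodination and cross-coupling; it sets out from 3 and comes back at 7. Compound 3 and but-2-ynal give, under the aldol conditions of step 2, (2R,3S)-3-hydroxy-2-(propan-2-yl)hex-4-ynal F1, which is methallylated with 4 exactly as in step 2 to (4R,5S,6S)-2-methyl-5-(propan-2-yl)non-1-en-7-yne-4,6-diol F2. trans-Hydroalumination with NaAlH2(OCH2CH2OMe)2 (aluminium held by the propargylic oxygen) and iodination (I2, −78 °C) give (4R,5S,6S,7Z)-8-iodo-2-methyl-5-(propan-2-yl)nona-1,7-diene-4,6-diol F3. Suzuki–Miyaura coupling of F3 with potassium but-3-enyltrifluoroborate (PdCl2(dppf), Cs2CO3, THF/H2O) then gives 7 with retention of the olefin geometry.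

Further compounds
F1 | step 3 | (2R,3S)-3-hydroxy-2-(propan-2-yl)hex-4-ynal | O=C[C@H](C(C)C)[C@H](O)C#CC
F2 | step 3 | (4R,5S,6S)-2-methyl-5-(propan-2-yl)non-1-en-7-yne-4,6-diol | O[C@H](CC(C)=C)[C@H](C(C)C)[C@H](O)C#CC
F3 | step 3 | (4R,5S,6S,7Z)-8-iodo-2-methyl-5-(propan-2-yl)nona-1,7-diene-4,6-diol | O[C@H](CC(C)=C)[C@H](C(C)C)[C@H](O)/C=C(C)\I
F4 | step 4 | (4R,5S,6S)-5-(propan-2-yl)nona-1,7-diyne-4,6-diol | O[C@H](CC#C)[C@H](C(C)C)[C@H](O)C#CC
F5 | step 4 | (1Z,4R,5S,6S)-1-iodo-2-methyl-5-(propan-2-yl)non-1-en-7-yne-4,6-diol | O[C@H](C/C(C)=C\I)[C@H](C(C)C)[C@H](O)C#CC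
F6 | step 4 | (4S,5S,6R,8Z)-8-methyl-5-(propan-2-yl)undeca-8,10-dien-2-yne-4,6-diol | O[C@H](C/C(C)=C\C=C)[C@H](C(C)C)[C@H](O)C#CC
F7 | step 4 | (2Z,4S,5S,6R,8Z)-2-iodo-8-methyl-5-(propan-2-yl)undeca-2,8,10-triene-4,6-diol | O[C@H](C/C(C)=C\C=C)[C@H](C(C)C)[C@H](O)/C=C(C)\I
F8 | step 4 | (2Z,4S,5S,6R,8Z)-11-(9-borabicyclo[3.3.1]nonan-9-yl)-2-iodo-8-methyl-5-(propan-2-yl)undeca-2,8-diene-4,6-diol | O[C@H](C/C(C)=C\CCB1C2CCCC1CCC2)[C@H](C(C)C)[C@H](O)/C=C(C)\I
F0 | step 6 | none | none
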